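The plan rests on disconnecting ring C at the C2–C3 bond. The feature used is the C2 methine, which carries both O1 and ring B: once ring B hangs on O1 as a benzyl group, C2 is an ether carbon whose hydrogens are doubly activated, while its neighbour C3, adjacent to the C4 ketone, is generated as a rhodium carbene from a terminal diazoketone. One intramolecular C–H insertion then makes C2–C3, closes ring C and sets C2. The precursor is a tris-TIPS-protected diazoacetyl phloroglucinol core bearing the lavandulyl chain and the ring-B benzyl ether, assembled from phloroacetophenone by Mitsunobu etherification, ortho-iodination and Negishi coupling, so the lavandulyl alkenes never meet acids or electrophiles.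

Key step: step 10

Catalyst remark: Rh2(PTTL)4 is defined as the enantiomer that gives the (2S) product.

Stereochemical remark: the side-chain centre comes from (R)-lavandulol and is never touched; it is R in 9–11 and S from 12 onward only because CH2–aryl ranks below isopropenyl, whereas CH2–O, CH2–I and CH2–Zn rank above it.

Design remarks: ring B is introduced as its benzylic alcohol because the corresponding 4-silyloxy-2-methoxybenzyl halide would ionise too readily. The acetyl group is present from the start, so no Friedel–Crafts acylation is run on a lavandulyl arene. All three phenols are TIPS ethers, which offer the carbenoid no α-oxy C–H and only a hindered, weakly basic oxygen at O5, and which fall together to buffered fluoride.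

Abbreviations in names: TIPS = triisopropylsilyl [tri(propan-2-yl)silyl]; lavandulyl = 5-methyl-2-(prop-1-en-2-yl)hex-4-en-1-yl; ring-B benzyl = [2-methoxy-4-(triisopropylsilyloxy)phenyl]methyl. Flavanone numbering (O1, C2, C3, C4; rings A, B, C) is used for the late compounds.

Step 1
Reactants: 1 4-hydroxy-2-methoxybenzaldehyde
Product: 2 2-methoxy-4-(triisopropylsilyloxy)benzaldehyde
Conditions: TIPSCl, imidazole, DMF, rt
Reagents that add atoms: triisopropylsilyl chloride, CC(C)[Si](Cl)(C(C)C)C(C)C
Why: Imidazole-promoted silylation of the only hydroxyl; the bulky TIPS ether should survive the hydride, Mitsunobu, iodination, organozinc and amide-base steps and fall to fluoride at the end.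

Step 2
Reactants: 2 2-methoxy-4-(triisopropylsilyloxy)benzaldehyde
Product: 3 [2-methoxy-4-(triisopropylsilyloxy)phenyl]methanol
Conditions: NaBH4, MeOH–THF, 0 °C
Reagents that add atoms: none
Why: Chemoselective borohydride reduction of the aryl aldehyde gives the benzylic alcohol, which is the form in which this electron-rich ring-B unit can be stored and coupled.

Step 3
Reactants: 4 1-(2,4,6-trihydroxyphenyl)ethanone (phloroacetophenone)
Product: 5 1-[2,6-dihydroxy-4-(triisopropylsilyloxy)phenyl]ethanone
Conditions: TIPSCl (1.0 equiv), imidazole, DMF, 0 °C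
Reagents that add atoms: triisopropylsilyl chloride, CC(C)[Si](Cl)(C(C)C)C(C)C
Why: Regioselective phenol silylation: the 4-hydroxyl, para to the acetyl group, is the most acidic and the only one not hydrogen-bonded to the carbonyl, so one equivalent of the bulky chloride should react there and leave a symmetric 2,6-diol.

Step 4
Reactants: 5 1-[2,6-dihydroxy-4-(triisopropylsilyloxy)phenyl]ethanone; 3 [2-methoxy-4-(triisopropylsilyloxy)phenyl]methanol
Product: 6 1-{2-hydroxy-6-[[2-methoxy-4-(triisopropylsilyloxy)phenyl]methoxy]-4-(triisopropylsilyloxy)phenyl}ethanone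
Conditions: PPh3, DIAD, THF, 0 °C to rt
Reagents that add atoms: none
Why: Mitsunobu etherification of a phenol with a primary benzylic alcohol under neutral conditions; the diol is symmetric, so only one mono-ether can form, and the remaining hydroxyl is then locked in a strong hydrogen bond to the ketone, which should hold the reaction at the mono-ether.

Step 5
Reactants: 6 1-{2-hydroxy-6-[[2-methoxy-4-(triisopropylsilyloxy)phenyl]methoxy]-4-(triisopropylsilyloxy)phenyl}ethanone
Product: 7 1-{2-hydroxy-3-iodo-6-[[2-methoxy-4-(triisopropylsilyloxy)phenyl]methoxy]-4-(triisopropylsilyloxy)phenyl}ethanone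
Conditions: BnMe3N+ ICl2−, NaHCO3, CH2Cl2–MeOH, rt
Reagents that add atoms: benzyltrimethylammonium dichloroiodate, C[N+](C)(C)Cc1ccccc1.Cl[I-]Cl
Why: Electrophilic aromatic iodination of a free phenol under weakly basic conditions, which 2-hydroxy-4,6-dialkoxyacetophenones undergo ortho to the chelated hydroxyl and under which aryl ethers such as ring B are not attacked without a Lewis acid.

Step 6
Reactants: 7 1-{2-hydroxy-3-iodo-6-[[2-methoxy-4-(triisopropylsilyloxy)phenyl]methoxy]-4-(triisopropylsilyloxy)phenyl}ethanone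
Product: 8 1-{3-iodo-6-[[2-methoxy-4-(triisopropylsilyloxy)phenyl]methoxy]-2,4-bis(triisopropylsilyloxy)phenyl}ethanone
Conditions: TIPSOTf, 2,6-lutidine, CH2Cl2, 0 °C to rt
Reagents that add atoms: triisopropylsilyl trifluoromethanesulfonate, CC(C)[Si](OS(=O)(=O)C(F)(F)F)(C(C)C)C(C)C
Why: A silyl triflate with a hindered pyridine base silylates even di-ortho-substituted, hydrogen-bonded phenols, and the benzyl ether and methyl ketone tolerate these buffered conditions.

Step 7
Reactants: 9 (R)-lavandulol, (2R)-5-methyl-2-(prop-1-en-2-yl)hex-4-en-1-ol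
Product: 10 (R)-lavandulyl iodide, (3R)-3-(iodomethyl)-2,6-dimethylhepta-1,5-diene
Conditions: I2, PPh3, imidazole, CH2Cl2, 0 °C to rt
Reagents that add atoms: iodine, II
Why: Appel-type iodination of the primary alcohol by SN2 displacement of an alkoxyphosphonium ion; the stereocentre is the neighbouring carbon and takes no part, and the neutral conditions leave both alkenes untouched.

Step 8
Reactants: 8 1-{3-iodo-6-[[2-methoxy-4-(triisopropylsilyloxy)phenyl]methoxy]-2,4-bis(triisopropylsilyloxy)phenyl}ethanone; 10 (R)-lavandulyl iodide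
Product: 12 1-{3-[(2S)-lavandulyl]-6-[[2-methoxy-4-(triisopropylsilyloxy)phenyl]methoxy]-2,4-bis(triisopropylsilyloxy)phenyl}ethanone, via (R)-lavandulylzinc iodide 11 (not isolated)
Conditions: 10, Zn (dust), LiCl, THF, 40 °C; then 8, Pd(OAc)2 (cat.), SPhos, THF, rt to 50 °C
Reagents that add atoms: zinc, [Zn] (retained only in 11)
Why: Negishi coupling of a primary alkylzinc iodide, made by LiCl-promoted zinc insertion, with an aryl iodide, for which the zerovalent palladium/SPhos system is established with di-ortho-substituted partners; the organozinc tolerates the ketone, and the stereocentre, β to zinc, is carried over unchanged.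

Step 9
Reactants: 12 1-{3-[(2S)-lavandulyl]-6-[[2-methoxy-4-(triisopropylsilyloxy)phenyl]methoxy]-2,4-bis(triisopropylsilyloxy)phenyl}ethanone
Product: 14 2-diazo-1-{3-[(2S)-lavandulyl]-6-[[2-methoxy-4-(triisopropylsilyloxy)phenyl]methoxy]-2,4-bis(triisopropylsilyloxy)phenyl}ethanone, via trifluoroacetyl diketone 13 (not isolated)
Conditions: LiN(SiMe3)2, THF, −78 °C; CF3CO2CH2CF3; AcOH quench; then MsN3, Et3N, H2O, MeCN, rt
Reagents that add atoms: 2,2,2-trifluoroethyl trifluoroacetate, O=C(OCC(F)(F)F)C(F)(F)F (trifluoroacetyl group, retained only in 13); methanesulfonyl azide, CS(=O)(=O)N=[N+]=[N-] (the two diazo nitrogens of 14)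
Why: Detrifluoroacetylative diazo transfer (a Regitz-type transfer): the kinetic lithium enolate of the methyl ketone is C-trifluoroacetylated to an activated 1,3-diketone, which takes the diazo group from the sulfonyl azide and loses the trifluoroacetyl group as the N-sulfonyl amide, all under basic conditions that spare the acid-labile benzyl ether.

Step 10
Reactants: 14 2-diazo-1-{3-[(2S)-lavandulyl]-6-[[2-methoxy-4-(triisopropylsilyloxy)phenyl]methoxy]-2,4-bis(triisopropylsilyloxy)phenyl}ethanone
Product: 15 (2S)-2-[2-methoxy-4-(triisopropylsilyloxy)phenyl]-6-[(2S)-lavandulyl]-5,7-bis(triisopropylsilyloxy)-2,3-dihydro-4H-chromen-4-one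
Conditions: Rh2(PTTL)4 (dirhodium tetrakis[N-phthaloyl-tert-leucinate] of the appropriate hand, divalent rhodium; 2 mol %), CH2Cl2, 0 °C, slow addition of 14 at high dilution
Reagents that add atoms: none
Why: Loss of N2 from 14 at the dirhodium core should give an electrophilic rhodium carbenoid at C3 that inserts into one O1–CH2–aryl C–H bond through a concerted, asynchronous three-centre transition state with hydride-transfer character; the closest known reaction type is the dirhodium-carboxylate-catalysed enantioselective intramolecular C–H insertion of ortho-alkoxyaryl diazoketones to 2-substituted chroman-4-ones. Ring C, six-membered, closes in the 1,6-insertion mode, the new C2–C3 bond joining the ends of the chain C3–C4–C4a–C8a–O1–C2. C2 is set by the catalyst: the chiral N-phthaloyl-tert-leucinate ligands let only one of the two benzylic hydrogens (diastereotopic only through the remote side-chain centre) reach the carbenoid, and insertion occurs with retention at carbon. The step needs chemoselectivity for C–H insertion over oxonium-ylide formation at O1 followed by benzyl shift, over attack by O5 and over alkene cyclopropanation, together with the choice between the two hydrogens. The substrate secures this through a C–H bond activated both by O1 and by the electron-rich ring B, a bulky TIPS ether at O5 that has no C–H within five- or six-membered reach, and lavandulyl alkenes that could reach the carbenoid only through a strained meta-bridged medium ring, while slow addition at high dilution suppresses intermolecular reaction.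

Step 11
Reactants: 15 (2S)-2-[2-methoxy-4-(triisopropylsilyloxy)phenyl]-6-[(2S)-lavandulyl]-5,7-bis(triisopropylsilyloxy)-2,3-dihydro-4H-chromen-4-one
Product: 16 (2S)-5,7-dihydroxy-2-(4-hydroxy-2-methoxyphenyl)-6-[(2S)-lavandulyl]-2,3-dihydro-4H-chromen-4-one (target)
Conditions: Bu4NF, AcOH (1:1), THF, 0 °C
Reagents that add atoms: none
Why: Fluoride-mediated desilylation cleaves the three aryl Si–O bonds, and the acetic acid buffer keeps the medium near neutral so that the flavanone should not open to the chalcone by retro-oxa-Michael reaction (which would scramble C2 and allow reclosure onto the other phenol) and the lavandulyl alkenes are not protonated.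

Compound list
1 | 4-hydroxy-2-methoxybenzaldehyde | COc1cc(O)ccc1C=O | starting material
2 | 2-methoxy-4-(triisopropylsilyloxy)benzaldehyde | COc1cc(O[Si](C(C)C)(C(C)C)C(C)C)ccc1C=O | intermediate
3 | [2-methoxy-4-(triisopropylsilyloxy)phenyl]methanol | COc1cc(O[Si](C(C)C)(C(C)C)C(C)C)ccc1CO | intermediate
4 | 1-(2,4,6-trihydroxyphenyl)ethanone (phloroacetophenone) | CC(=O)c1c(O)cc(O)cc1O | starting material
5 | 1-[2,6-dihydroxy-4-(triisopropylsilyloxy)phenyl]ethanone | CC(=O)c1c(O)cc(O[Si](C(C)C)(C(C)C)C(C)C)cc1O | intermediate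
6 | 1-{2-hydroxy-6-[[2-methoxy-4-(triisopropylsilyloxy)phenyl]methoxy]-4-(triisopropylsilyloxy)phenyl}ethanone | CC(=O)c1c(O)cc(O[Si](C(C)C)(C(C)C)C(C)C)cc1OCc1ccc(O[Si](C(C)C)(C(C)C)C(C)C)cc1OC | intermediate
7 | 1-{2-hydroxy-3-iodo-6-[[2-methoxy-4-(triisopropylsilyloxy)phenyl]methoxy]-4-(triisopropylsilyloxy)phenyl}ethanone | CC(=O)c1c(O)c(I)c(O[Si](C(C)C)(C(C)C)C(C)C)cc1OCc1ccc(O[Si](C(C)C)(C(C)C)C(C)C)cc1OC | intermediate
8 | 1-{3-iodo-6-[[2-methoxy-4-(triisopropylsilyloxy)phenyl]methoxy]-2,4-bis(triisopropylsilyloxy)phenyl}ethanone | CC(=O)c1c(O[Si](C(C)C)(C(C)C)C(C)C)c(I)c(O[Si](C(C)C)(C(C)C)C(C)C)cc1OCc1ccc(O[Si](C(C)C)(C(C)C)C(C)C)cc1OC | intermediate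
9 | (R)-lavandulol, (2R)-5-methyl-2-(prop-1-en-2-yl)hex-4-en-1-ol | C=C(C)[C@@H](CC=C(C)C)CO | starting material
10 | (R)-lavandulyl iodide, (3R)-3-(iodomethyl)-2,6-dimethylhepta-1,5-diene | C=C(C)[C@@H](CC=C(C)C)CI | intermediate
11 | (R)-lavandulylzinc iodide | C=C(C)[C@@H](CC=C(C)C)C[Zn]I | intermediate (not isolated)
12 | 1-{3-[(2S)-5-methyl-2-(prop-1-en-2-yl)hex-4-en-1-yl]-6-[[2-methoxy-4-(triisopropylsilyloxy)phenyl]methoxy]-2,4-bis(triisopropylsilyloxy)phenyl}ethanone | C=C(C)[C@@H](CC=C(C)C)Cc1c(O[Si](C(C)C)(C(C)C)C(C)C)cc(OCc2ccc(O[Si](C(C)C)(C(C)C)C(C)C)cc2OC)c(C(C)=O)c1O[Si](C(C)C)(C(C)C)C(C)C | intermediate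
13 | 4,4,4-trifluoro-1-{3-[(2S)-5-methyl-2-(prop-1-en-2-yl)hex-4-en-1-yl]-6-[[2-methoxy-4-(triisopropylsilyloxy)phenyl]methoxy]-2,4-bis(triisopropylsilyloxy)phenyl}butane-1,3-dione | C=C(C)[C@@H](CC=C(C)C)Cc1c(O[Si](C(C)C)(C(C)C)C(C)C)cc(OCc2ccc(O[Si](C(C)C)(C(C)C)C(C)C)cc2OC)c(C(=O)CC(=O)C(F)(F)F)c1O[Si](C(C)C)(C(C)C)C(C)C | intermediate (not isolated)
14 | 2-diazo-1-{3-[(2S)-5-methyl-2-(prop-1-en-2-yl)hex-4-en-1-yl]-6-[[2-methoxy-4-(triisopropylsilyloxy)phenyl]methoxy]-2,4-bis(triisopropylsilyloxy)phenyl}ethanone | C=C(C)[C@@H](CC=C(C)C)Cc1c(O[Si](C(C)C)(C(C)C)C(C)C)cc(OCc2ccc(O[Si](C(C)C)(C(C)C)C(C)C)cc2OC)c(C(=O)C=[N+]=[N-])c1O[Si](C(C)C)(C(C)C)C(C)C | intermediate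
15 | (2S)-2-[2-methoxy-4-(triisopropylsilyloxy)phenyl]-6-[(2S)-5-methyl-2-(prop-1-en-2-yl)hex-4-en-1-yl]-5,7-bis(triisopropylsilyloxy)-2,3-dihydro-4H-chromen-4-one | C=C(C)[C@@H](CC=C(C)C)Cc1c(O[Si](C(C)C)(C(C)C)C(C)C)cc2c(c1O[Si](C(C)C)(C(C)C)C(C)C)C(=O)C[C@@H](c1ccc(O[Si](C(C)C)(C(C)C)C(C)C)cc1OC)O2 | intermediate
16 | (2S)-5,7-dihydroxy-2-(4-hydroxy-2-methoxyphenyl)-6-[(2S)-5-methyl-2-(prop-1-en-2-yl)hex-4-en-1-yl]-2,3-dihydro-4H-chromen-4-one | C=C(C)[C@@H](CC=C(C)C)Cc1c(O)cc2c(c1O)C(=O)C[C@@H](c1ccc(O)cc1OC)O2 | target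

Total step count: 11.
Longest linear sequence: 9 steps (1 → 2 → 3 → 6 → 7 → 8 → 12 → 14 → 15 → 16; steps 1, 2, 4, 5, 6, 8, 9, 10, 11). From phloroacetophenone 4 it is 8 steps and from (R)-lavandulol 9 it is 5 steps.

Steps most likely to fail

Step 10. What may go wrong: capture of the carbenoid by the O1 lone pair and [1,2]-benzyl shift of the resulting oxonium ylide (ring contraction to a benzofuranone), or weak discrimination between the two benzylic hydrogens. The fallback sets out from 5 and returns at 15. It sets C2 instead by rhodium-catalysed asymmetric 1,4-addition of an arylboron reagent to a chromone (Hayashi–Miyaura reaction), forming C2–C1′. Heating 5 with N,N-dimethylformamide dimethyl acetal should give the enaminone (E)-1-[2,6-dihydroxy-4-(triisopropylsilyloxy)phenyl]-3-(dimethylamino)prop-2-en-1-one F1. On mildly acidic work-up this cyclises through either of the two equivalent hydroxyls, with loss of dimethylamine, to 5-hydroxy-7-(triisopropylsilyloxy)-4H-chromen-4-one F2. Iodination ortho to the chelated hydroxyl (BnMe3N+ ICl2−, NaHCO3) gives 5-hydroxy-6-iodo-7-(triisopropylsilyloxy)-4H-chromen-4-one F3. Silylation (TIPSOTf, 2,6-lutidine) gives 6-iodo-5,7-bis(triisopropylsilyloxy)-4H-chromen-4-one F4. Negishi coupling with 11 (Pd(OAc)2, SPhos) gives 6-[(2S)-5-methyl-2-(prop-1-en-2-yl)hex-4-en-1-yl]-5,7-bis(triisopropylsilyloxy)-4H-chromen-4-one F5. Commercial 3-methoxy-4-(4,4,5,5-tetramethyl-1,3,2-dioxaborolan-2-yl)phenol is silylated (TIPSCl, imidazole) to triisopropyl[3-methoxy-4-(4,4,5,5-tetramethyl-1,3,2-dioxaborolan-2-yl)phenoxy]silane F6. F6 is then added to F5 with [Rh(OH)(cod)]2 (monovalent rhodium; cod = cycloocta-1,5-diene) and a chiral diene or bisphosphine ligand in aqueous dioxane, the ligand enantiomer being chosen for the (2S) product, to give 15.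

Step 8. What may go wrong: slow oxidative addition or transmetalation at a C–I bond flanked by two TIPS ethers, so that protodeiodination of 8 or β-hydride elimination from the lavandulyl–palladium intermediate takes over. The fallback sets out from 7 (with 11 generated from 10 as in step 8) and returns at 12. It reverses the order of silylation and coupling so that the C–C bond is made on the much less crowded iodophenol. 11 is added slowly to 7 with Pd(OAc)2 and SPhos, conditions under which cross-coupling should outrun protonation of the alkylzinc by the phenol. This gives 1-{2-hydroxy-3-[(2S)-5-methyl-2-(prop-1-en-2-yl)hex-4-en-1-yl]-6-[[2-methoxy-4-(triisopropylsilyloxy)phenyl]methoxy]-4-(triisopropylsilyloxy)phenyl}ethanone F7. Silylation of the remaining hydroxyl with TIPSOTf and 2,6-lutidine then gives 12.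

Step 5. What may go wrong: competing iodination of the electron-rich ring B or at the position para to the hydroxyl, over-iodination, or acid-induced loss of the benzyl ether. The fallback sets out from 5 and returns at 7. It introduces the halogen before ring B is present. Mono-iodination of the symmetric diol 5 (one equivalent of BnMe3N+ ICl2−, NaHCO3; the two free ring positions are equivalent) gives 1-[2,6-dihydroxy-3-iodo-4-(triisopropylsilyloxy)phenyl]ethanone F8. Mitsunobu etherification with 3 (PPh3, DIAD) should then be directed by sterics to the hydroxyl that is not flanked by iodine, giving 7.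

Further compounds
F1 | step 10 | (E)-1-[2,6-dihydroxy-4-(triisopropylsilyloxy)phenyl]-3-(dimethylamino)prop-2-en-1-one | CN(C)/C=C/C(=O)c1c(O)cc(O[Si](C(C)C)(C(C)C)C(C)C)cc1O
F2 | step 10 | 5-hydroxy-7-(triisopropylsilyloxy)-4H-chromen-4-one | O=c1ccoc2cc(O[Si](C(C)C)(C(C)C)C(C)C)cc(O)c12
F3 | step 10 | 5-hydroxy-6-iodo-7-(triisopropylsilyloxy)-4H-chromen-4-one | O=c1ccoc2cc(O[Si](C(C)C)(C(C)C)C(C)C)c(I)c(O)c12
F4 | step 10 | 6-iodo-5,7-bis(triisopropylsilyloxy)-4H-chromen-4-one | O=c1ccoc2cc(O[Si](C(C)C)(C(C)C)C(C)C)c(I)c(O[Si](C(C)C)(C(C)C)C(C)C)c12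
F5 | step 10 | 6-[(2S)-5-methyl-2-(prop-1-en-2-yl)hex-4-en-1-yl]-5,7-bis(triisopropylsilyloxy)-4H-chromen-4-one | C=C(C)[C@@H](CC=C(C)C)Cc1c(O[Si](C(C)C)(C(C)C)C(C)C)cc2occc(=O)c2c1O[Si](C(C)C)(C(C)C)C(C)C
F6 | step 10 | triisopropyl[3-methoxy-4-(4,4,5,5-tetramethyl-1,3,2-dioxaborolan-2-yl)phenoxy]silane | COc1cc(O[Si](C(C)C)(C(C)C)C(C)C)ccc1B1OC(C)(C)C(C)(C)O1
F7 | step 8 | 1-{2-hydroxy-3-[(2S)-5-methyl-2-(prop-1-en-2-yl)hex-4-en-1-yl]-6-[[2-methoxy-4-(triisopropylsilyloxy)phenyl]methoxy]-4-(triisopropylsilyloxy)phenyl}ethanone | C=C(C)[C@@H](CC=C(C)C)Cc1c(O[Si](C(C)C)(C(C)C)C(C)C)cc(OCc2ccc(O[Si](C(C)C)(C(C)C)C(C)C)cc2OC)c(C(C)=O)c1O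
F8 | step 5 | 1-[2,6-dihydroxy-3-iodo-4-(triisopropylsilyloxy)phenyl]ethanone | CC(=O)c1c(O)cc(O[Si](C(C)C)(C(C)C)C(C)C)c(I)c1O
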